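**Retrosynthetic overview**

1. Feature: the benzo ring of the isoquinoline (C4a–C5–C6–C7–C8–C8a) is a phenol whose hydroxyl carbon C8 is bonded to the fusion atom C8a and to C7, the carbon holding the C7–C1′ biaryl bond. With C5 and C6 unsubstituted, this is the imprint of a ketene carbon that has closed onto an arene.
2. C6–H ⇒ C6–SMe: a sulfur atom, removed last, is placed at C6 to polarise an alkyne.
3. Key cut of the benzo ring at C4a–C5, C5–C6, C7–C8 and C8–C8a ⇒ 4-(diazoacetyl)-2,6-dimethylpyridine (pyridine ring bought intact, its two ortho carbons equivalent) plus a naphthyl alkynyl methyl sulfide (the biaryl bond already exists as the aryl–alkyne bond).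
4. Alkynyl sulfide ⇒ 1-bromo-4,5-dimethoxy-7-methylnaphthalene (Sonogashira) ⇒ Stobbe condensation and Friedel–Crafts ring closure from 2-bromo-5-methoxybenzaldehyde and dimethyl succinate.
5. Ring order: the second naphthalene ring (step 4), then the isoquinoline carbocycle (step 12); no other ring is made.

Key step: step 12

Assumption: the C7–C1′ axis of the target has only OH and H as ortho groups on the isoquinoline side and is treated as configurationally undefined, as in the given SMILES; the methylsulfanyl intermediate of the key step should form as a racemate of atropisomers, and this is of no consequence.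

**Route**

Step 1
Reactants: 1 2,6-dimethylisonicotinic acid
Product: 2 2,6-dimethylpyridine-4-carbonyl chloride hydrochloride
Conditions: (COCl)2, DMF (cat.), CH2Cl2, 0 °C to rt; concentrate
Reagents that add atoms: oxalyl chloride, O=C(Cl)C(Cl)=O
Why: Acid chloride formation through the Vilsmeier-type chloroiminium species from DMF and oxalyl chloride is general for pyridinecarboxylic acids, and the ring nitrogen holds the HCl so that the salt is left on evaporation.

Step 2
Reactants: 2 2,6-dimethylpyridine-4-carbonyl chloride hydrochloride
Product: 3 2-diazo-1-(2,6-dimethylpyridin-4-yl)ethan-1-one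
Conditions: TMSCHN2 (2 M in hexanes), Et3N, MeCN/THF, 0 °C to rt
Reagents that add atoms: trimethylsilyldiazomethane, C[Si](C)(C)C=[N+]=[N-]
Why: Acylation of the diazoalkane carbon by the aroyl chloride followed by chloride-induced loss of the silyl group (first stage of an Arndt–Eistert sequence) should give the diazomethyl ketone, Et3N taking up the HCl of the salt so that no chloromethyl ketone forms, and an aroyl chloride without α-hydrogen having no ketene pathway.

Step 3
Reactants: 4 2-bromo-5-methoxybenzaldehyde; 5 dimethyl succinate
Product: 6 (3E)-4-(2-bromo-5-methoxyphenyl)-3-(methoxycarbonyl)but-3-enoic acid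
Conditions: NaOMe, MeOH, reflux; then aq. HCl
Reagents that add atoms: none
Why: Stobbe condensation, in which aldol addition of the succinate enolate, lactonisation and base-induced opening of the paraconic ester give the half-ester with the aryl group cis to the CH2CO2H arm (E alkene), as the later ring closure requires.

Step 4
Reactants: 6 (3E)-4-(2-bromo-5-methoxyphenyl)-3-(methoxycarbonyl)but-3-enoic acid
Product: 8 methyl 4-acetoxy-8-bromo-5-methoxynaphthalene-2-carboxylate, via naphthol 7 (not isolated)
Conditions: Ac2O, NaOAc, 140 °C
Reagents that add atoms: acetic anhydride, CC(=O)OC(C)=O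
Why: The mixed anhydride acylates the ring intramolecularly (Friedel–Crafts acylation) at the only free ortho carbon, which the ortho methoxy group activates while bromine blocks the other, and naphthol 7 formed on enolisation is acetylated in situ.

Step 5
Reactants: 8 methyl 4-acetoxy-8-bromo-5-methoxynaphthalene-2-carboxylate
Product: 9 5-bromo-3-(hydroxymethyl)-8-methoxynaphthalen-1-ol
Conditions: LiAlH4, THF, 0 °C to rt
Reagents that add atoms: none
Why: Hydride reduction with LiAlH4 takes the methyl ester to the primary alcohol and cleaves the aryl acetate in the same operation, and an aryl bromide is not reduced at this temperature.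

Step 6
Reactants: 9 5-bromo-3-(hydroxymethyl)-8-methoxynaphthalen-1-ol
Product: 10 (8-bromo-4,5-dimethoxynaphthalen-2-yl)methanol
Conditions: MeI, K2CO3, acetone, reflux
Reagents that add atoms: iodomethane, CI
Why: Williamson O-methylation in which K2CO3 deprotonates only the naphthol and not the benzylic alcohol, so that methylation should be chemoselective.

Step 7
Reactants: 10 (8-bromo-4,5-dimethoxynaphthalen-2-yl)methanol
Product: 11 1-bromo-7-(bromomethyl)-4,5-dimethoxynaphthalene
Conditions: CBr4, PPh3, CH2Cl2, 0 °C
Reagents that add atoms: carbon tetrabromide, BrC(Br)(Br)Br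
Why: Appel reaction of a primary benzylic alcohol under neutral conditions that leave the electron-rich ring and the aryl bromide untouched.

Step 8
Reactants: 11 1-bromo-7-(bromomethyl)-4,5-dimethoxynaphthalene
Product: 12 1-bromo-4,5-dimethoxy-7-methylnaphthalene
Conditions: LiBHEt3, THF, −78 to 0 °C
Reagents that add atoms: none
Why: SN2 displacement of the benzylic bromide by hydride from LiBHEt3, which does not attack an aryl C–Br bond at low temperature.

Step 9
Reactants: 12 1-bromo-4,5-dimethoxy-7-methylnaphthalene; 13 ethynyltrimethylsilane
Product: 14 [(4,5-dimethoxy-7-methylnaphthalen-1-yl)ethynyl]trimethylsilane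
Conditions: Pd(PhCN)2Cl2 (3 mol%), [HP(t-Bu)3]BF4 (6 mol%), CuI (2 mol%), i-Pr2NH, 1,4-dioxane, 45 °C
Reagents that add atoms: none
Why: Sonogashira coupling in which the bulky, electron-rich P(t-Bu)3 ligand drives oxidative addition into the electron-rich, peri-flanked C–Br bond near room temperature.

Step 10
Reactants: 14 [(4,5-dimethoxy-7-methylnaphthalen-1-yl)ethynyl]trimethylsilane
Product: 15 1-ethynyl-4,5-dimethoxy-7-methylnaphthalene
Conditions: K2CO3, MeOH/THF, rt
Reagents that add atoms: none
Why: Methoxide-induced protodesilylation of the C(sp)–Si bond, to which the aryl ethers are inert.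

Step 11
Reactants: 15 1-ethynyl-4,5-dimethoxy-7-methylnaphthalene
Product: 17 4,5-dimethoxy-7-methyl-1-[(methylsulfanyl)ethynyl]naphthalene, via lithium acetylide 16 (not isolated)
Conditions: n-BuLi, THF, −78 °C; then MeSSMe, −78 °C to rt
Reagents that add atoms: dimethyl disulfide, CSSC; n-butyllithium, [Li]CCCC (supplies the lithium of 16 only)
Why: Deprotonation of the terminal alkyne and sulfenylation of lithium acetylide 16 at sulfur by the disulfide, the standard way to alkynyl sulfides, run cold so that the thiolate set free does not add to the product.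

Step 12
Reactants: 3 2-diazo-1-(2,6-dimethylpyridin-4-yl)ethan-1-one; 17 4,5-dimethoxy-7-methyl-1-[(methylsulfanyl)ethynyl]naphthalene
Product: 22 7-(4,5-dimethoxy-7-methylnaphthalen-1-yl)-1,3-dimethyl-6-(methylsulfanyl)isoquinolin-8-ol, via pyridylketene 18 (not isolated), via cyclobutenone 19 (not isolated), via dienylketene 20 (not isolated), via dienone tautomer 21 (not isolated)
Conditions: hν (400–450 nm LED), 3 (1.5 equiv), degassed ClCH2CH2Cl, 20 °C; then 80 °C
Reagents that add atoms: none
Why: Excitation of the n→π* band of 3 expels N2 with a 1,2-shift of the pyridyl group (photochemical Wolff rearrangement, C4a–C5) to give ketene 18, which the sulfur-polarised alkyne 17 captures in a [2+2] cycloaddition that joins the naphthyl-bearing alkyne carbon to the ketene carbonyl carbon (C7–C8) and the sulfur-bearing carbon to the ketene CH (C5–C6), giving cyclobutenone 19. At 80 °C 19 opens reversibly (4π electrocyclic) to dienylketene 20, whose 3E isomer closes the only ring that is kept, the six-membered carbocycle C4a–C5–C6–C7–C8–C8a, by thermal 6π electrocyclisation of the ketene carbon onto a pyridine carbon ortho to the side chain (C8–C8a), and tautomerisation of dienone 21 restores both aromatic rings and leaves the C8 hydroxyl. The closest known reaction type is the Danheiser benzannulation of aryl and heteroaryl diazomethyl ketones with heteroatom-substituted alkynes, and dienylketene closure onto a pyridine carbon is also the ring-forming event when 4-pyridylcyclobutenones are ring-expanded thermally to quinoline and isoquinoline hydroquinones. The step needs [2+2] regioselectivity, which the sulfur lone pair secures by making the naphthyl-bearing carbon the nucleophilic terminus (the polarisation that makes aryl alkynyl sulfides hydrate to arylacetic thioesters) against the weaker, opposed push of the 4-methoxynaphthyl group; it needs no site selectivity in the closure because the two ortho carbons of the 2,6-dimethylpyridin-4-yl group are equivalent. The two methyl groups also shield the ring nitrogen from the ketene, the π-deficient ring makes the ketene more electrophilic toward the moderately nucleophilic alkyne, and visible light leaves the naphthalene chromophore unexcited. No stereocentre is kept: C4 of 19 and C8a of 21 are erased by ring opening and tautomerisation, and the hindered C7–C1′ axis of 22 should arise as a racemate.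

Step 13
Reactants: 22 7-(4,5-dimethoxy-7-methylnaphthalen-1-yl)-1,3-dimethyl-6-(methylsulfanyl)isoquinolin-8-ol
Product: 23 dioncophylleine D, 7-(4,5-dimethoxy-7-methylnaphthalen-1-yl)-1,3-dimethylisoquinolin-8-ol
Conditions: Raney Ni (W-2, deactivated by refluxing in acetone), EtOH/acetone, reflux
Reagents that add atoms: none
Why: Reductive desulfurisation (hydrogenolysis of the aryl C–S bond on hydrogen-loaded nickel), with the catalyst deactivated by acetone so that the pyridine and naphthalene rings are not hydrogenated; loss of the sulfur also lowers the rotation barrier of the biaryl axis.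

**Compound list**

1 | 2,6-dimethylisonicotinic acid | Cc1cc(C(=O)O)cc(C)n1 | starting material
2 | 2,6-dimethylpyridine-4-carbonyl chloride hydrochloride | Cc1cc(C(=O)Cl)cc(C)[nH+]1.[Cl-] | intermediate
3 | 2-diazo-1-(2,6-dimethylpyridin-4-yl)ethan-1-one | Cc1cc(C(=O)C=[N+]=[N-])cc(C)n1 | intermediate
4 | 2-bromo-5-methoxybenzaldehyde | COc1ccc(Br)c(C=O)c1 | starting material
5 | dimethyl succinate | COC(=O)CCC(=O)OC | starting material
6 | (3E)-4-(2-bromo-5-methoxyphenyl)-3-(methoxycarbonyl)but-3-enoic acid | COC(=O)/C(CC(=O)O)=C/c1cc(OC)ccc1Br | intermediate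
7 | methyl 8-bromo-4-hydroxy-5-methoxynaphthalene-2-carboxylate | COC(=O)c1cc(O)c2c(OC)ccc(Br)c2c1 | intermediate
8 | methyl 4-acetoxy-8-bromo-5-methoxynaphthalene-2-carboxylate | COC(=O)c1cc(OC(C)=O)c2c(OC)ccc(Br)c2c1 | intermediate
9 | 5-bromo-3-(hydroxymethyl)-8-methoxynaphthalen-1-ol | OCc1cc(O)c2c(OC)ccc(Br)c2c1 | intermediate
10 | (8-bromo-4,5-dimethoxynaphthalen-2-yl)methanol | OCc1cc(OC)c2c(OC)ccc(Br)c2c1 | intermediate
11 | 1-bromo-7-(bromomethyl)-4,5-dimethoxynaphthalene | BrCc1cc(OC)c2c(OC)ccc(Br)c2c1 | intermediate
12 | 1-bromo-4,5-dimethoxy-7-methylnaphthalene | Cc1cc(OC)c2c(OC)ccc(Br)c2c1 | intermediate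
13 | ethynyltrimethylsilane | C#C[Si](C)(C)C | starting material
14 | [(4,5-dimethoxy-7-methylnaphthalen-1-yl)ethynyl]trimethylsilane | COc1ccc(C#C[Si](C)(C)C)c2cc(C)cc(OC)c12 | intermediate
15 | 1-ethynyl-4,5-dimethoxy-7-methylnaphthalene | COc1ccc(C#C)c2cc(C)cc(OC)c12 | intermediate
16 | lithium (4,5-dimethoxy-7-methylnaphthalen-1-yl)acetylide | [Li]C#Cc1ccc(OC)c2c(OC)cc(C)cc12 | intermediate
17 | 4,5-dimethoxy-7-methyl-1-[(methylsulfanyl)ethynyl]naphthalene | CSC#Cc1ccc(OC)c2c(OC)cc(C)cc12 | intermediate
18 | 2-(2,6-dimethylpyridin-4-yl)ethen-1-one (pyridylketene) | Cc1cc(C=C=O)cc(C)n1 | intermediate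
19 | 4-(2,6-dimethylpyridin-4-yl)-2-(4,5-dimethoxy-7-methylnaphthalen-1-yl)-3-(methylsulfanyl)cyclobut-2-en-1-one (racemic) | O=C1C(c2ccc(OC)c3c(OC)cc(C)cc23)=C(SC)C1c1cc(C)nc(C)c1 | intermediate
20 | (3E)-4-(2,6-dimethylpyridin-4-yl)-2-(4,5-dimethoxy-7-methylnaphthalen-1-yl)-3-(methylsulfanyl)buta-1,3-dien-1-one | O=C=C(c1ccc(OC)c2c(OC)cc(C)cc12)/C(SC)=C\c1cc(C)nc(C)c1 | intermediate
21 | 7-(4,5-dimethoxy-7-methylnaphthalen-1-yl)-1,3-dimethyl-6-(methylsulfanyl)-8aH-isoquinolin-8-one (racemic) | O=C1C(c2ccc(OC)c3c(OC)cc(C)cc23)=C(SC)C=C2C=C(C)N=C(C)C21 | intermediate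
22 | 7-(4,5-dimethoxy-7-methylnaphthalen-1-yl)-1,3-dimethyl-6-(methylsulfanyl)isoquinolin-8-ol | COc1ccc(-c2c(SC)cc3cc(C)nc(C)c3c2O)c2cc(C)cc(OC)c12 | intermediate
23 | dioncophylleine D | COc1ccc(-c2ccc3cc(C)nc(C)c3c2O)c2cc(C)cc(OC)c12 | target

**Totals**

Total step count: 13. Longest linear sequence: 11 steps (steps 3 to 13).

**Steps most likely to fail**

Step 12. The ketene may be lost by dimerisation or by addition of the ring nitrogen before the hindered, only moderately nucleophilic alkynyl sulfide intercepts it. The naphthyl alkynyl sulfide may also compete for light and degrade, the [2+2] regiochemistry may erode, and closure onto the π-deficient ring may be slow enough that the cyclobutenone accumulates. The fallback makes the ketene in the dark and stages the sequence. It sets out from diazoketone 3: silver-catalysed Wolff rearrangement with water capture (PhCO2Ag cat., Et3N, THF/H2O, rt) should give (2,6-dimethylpyridin-4-yl)acetic acid F1, and oxalyl chloride with catalytic DMF should give (2,6-dimethylpyridin-4-yl)acetyl chloride hydrochloride F2. Slow addition of F2 to alkynyl sulfide 17 and Et3N in toluene at 60–80 °C generates ketene 18 by dehydrochlorination and should give cyclobutenone 19, which is isolated here. Heating 19 in toluene at 110 °C brings the route back to 22.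

Step 13. Hydrogenation may run on into the pyridine or naphthalene ring, or C–S cleavage at the hindered C6 position may stall while the basic product stays adsorbed on the metal. The fallback is a homogeneous nickel-catalysed reductive cleavage that sets out from 22: Ni(PPh3)2Cl2 (cat.) and excess i-PrMgBr in THF/toluene at 80 °C, the first equivalent deprotonating the phenol. Zerovalent nickel formed in situ inserts into the C6–SMe bond, the isopropyl group is transferred and loses propene by β-hydride elimination, and C–H reductive elimination arrives directly at target 23. This fallback makes no new compound (F0).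

Step 9. Oxidative addition into the electron-rich, peri-flanked C–Br bond may be slow, so that oxidative homocoupling of the alkyne and hydrodebromination take over. The fallback builds the alkyne from a carbonyl group instead. It sets out from bromide 12: bromine–lithium exchange (n-BuLi, THF, −78 °C) and formylation with DMF should give 4,5-dimethoxy-7-methylnaphthalene-1-carbaldehyde F3. Seyferth–Gilbert homologation with the Ohira–Bestmann reagent (dimethyl (1-diazo-2-oxopropyl)phosphonate, K2CO3, MeOH, rt) should then give terminal alkyne 15, where the route is rejoined and 14 is bypassed.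

**Further compounds**

F1 | step 12 | (2,6-dimethylpyridin-4-yl)acetic acid | Cc1cc(CC(=O)O)cc(C)n1
F2 | step 12 | (2,6-dimethylpyridin-4-yl)acetyl chloride hydrochloride | Cc1cc(CC(=O)Cl)cc(C)[nH+]1.[Cl-]
F0 | step 13 | none | none
F3 | step 9 | 4,5-dimethoxy-7-methylnaphthalene-1-carbaldehyde | COc1ccc(C=O)c2cc(C)cc(OC)c12
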